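The flavone's ring C is opened at O1–C8a and C4–C4a. Because C8a and C4a are neighbours on ring A and C4a is flanked by the C5 oxygen, both bonds can be made on an aryne spanning these two carbons: a 3-arylpropiolate adds through oxygen at C8a and its acyl group shifts to C4a, giving the ortho-hydroxyaryl ynone in one operation. The aryne comes from a 2-(trimethylsilyl)aryl triflate of a symmetric 4-alkyl-3,5-bis(benzyloxy)phenol that already carries the (1S,2S) side chain, itself assembled acyclically by Ireland–Claisen rearrangement, Felkin–Anh allylation and ring-closing metathesis. Amine-mediated 6-endo closure and global deprotection finish the synthesis.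

Key step: step 16

Remark: C2–C8a are flavone locants; C1'–C6' are the cyclohexane carbons (C1' bears the CH2, C2' the hydroxyl, C6' the geminal methyls); the side chain is read as (1'S,2'S), hydroxyl trans to the arylmethyl group.

Step 1
Reactants: 1 2,4,6-trihydroxybenzaldehyde
Product: 2 2,6-dihydroxy-4-(triisopropylsilyloxy)benzaldehyde
Conditions: iPr3SiCl (1.0 equiv), imidazole, DMF, 0 °C
Reagents that add atoms: triisopropylsilyl chloride, CC(C)[Si](Cl)(C(C)C)C(C)C
Why: Silyl ether formation should go to the 4-hydroxyl, because the 2- and 6-hydroxyls are hydrogen-bonded to and flanked by the formyl group while the para phenol is the most acidic and accessible one.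

Step 2
Reactants: 2 2,6-dihydroxy-4-(triisopropylsilyloxy)benzaldehyde
Product: 3 2,6-bis(benzyloxy)-4-(triisopropylsilyloxy)benzaldehyde
Conditions: BnOH, PPh3, DIAD, THF, 0 °C → rt
Reagents that add atoms: benzyl alcohol, OCc1ccccc1
Why: Double Mitsunobu etherification benzylates the acidic ortho phenols under neutral conditions, which spares the aryl silyl ether para to the formyl group that carbonate bases would cleave.

Step 3
Reactants: 3 2,6-bis(benzyloxy)-4-(triisopropylsilyloxy)benzaldehyde; 4 Meldrum's acid (2,2-dimethyl-1,3-dioxane-4,6-dione)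
Product: 8 3-[2,6-bis(benzyloxy)-4-(triisopropylsilyloxy)phenyl]propanoic acid, via arylidene Meldrum's acid 5 (not isolated), via arylmethyl Meldrum's acid 6 (not isolated), via arylmethylmalonic acid 7 (not isolated)
Conditions: Hantzsch ester (diethyl 2,6-dimethyl-1,4-dihydropyridine-3,5-dicarboxylate), L-proline (cat.), EtOH, rt; then pyridine–H2O (9:1), 100 °C
Reagents that add atoms: water, O
Why: Knoevenagel condensation, Hantzsch-ester transfer hydrogenation of the alkylidene Meldrum's acid and hydrolytic decarboxylation in one flask should turn the hindered, electron-rich aldehyde into the arylpropanoic acid without acid or base strong enough to touch the silyl or benzyl ethers.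

Step 4
Reactants: 9 mesityl oxide (4-methylpent-3-en-2-one)
Product: 10 (R)-4-methylpent-3-en-2-ol
Conditions: (S)-2-methyl-CBS-oxazaborolidine (10 mol%), catecholborane, toluene, −78 °C; then MeOH, aq. NaOH
Reagents that add atoms: none
Why: Corey–Bakshi–Shibata reduction, in which the (S)-oxazaborolidine binds the ketone with the alkenyl group as the large substituent and delivers hydride to the face that gives the (R)-carbinol, while catecholborane at low temperature leaves the alkene alone.

Step 5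
Reactants: 8 3-[2,6-bis(benzyloxy)-4-(triisopropylsilyloxy)phenyl]propanoic acid; 10 (R)-4-methylpent-3-en-2-ol
Product: 11 (2R)-4-methylpent-3-en-2-yl 3-[2,6-bis(benzyloxy)-4-(triisopropylsilyloxy)phenyl]propanoate
Conditions: DCC, DMAP (cat.), CH2Cl2, 0 °C → rt
Reagents that add atoms: none
Why: Steglich esterification joins the unhindered acid and the secondary allylic alcohol under neutral conditions, so the carbinol centre is retained and no allylic transposition occurs.

Step 6
Reactants: 11 (2R)-4-methylpent-3-en-2-yl 3-[2,6-bis(benzyloxy)-4-(triisopropylsilyloxy)phenyl]propanoate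
Product: 14 (2S,4E)-2-[2,6-bis(benzyloxy)-4-(triisopropylsilyloxy)benzyl]-3,3-dimethylhex-4-enoic acid, via silyl ketene acetal 12 (not isolated), via trimethylsilyl ester 13 (not isolated)
Conditions: LiN(iPr)2 (LDA), THF, −78 °C; Me3SiCl; −78 → 55 °C; then 1 M HCl
Reagents that add atoms: none
Why: Ireland–Claisen rearrangement, in which kinetic enolisation in THF gives the (E)-silyl ketene acetal and the chair transition state with the carbinol methyl equatorial transfers the (R) centre of the ester to C1' as (S) while forming the C1'–C6' bond to the quaternary carbon and an (E)-propenyl group.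

Step 7
Reactants: 14 (2S,4E)-2-[2,6-bis(benzyloxy)-4-(triisopropylsilyloxy)benzyl]-3,3-dimethylhex-4-enoic acid
Product: 15 (3S,5E)-3-[2,6-bis(benzyloxy)-4-(triisopropylsilyloxy)benzyl]-4,4-dimethylhept-5-en-2-one
Conditions: MeLi (2.5 equiv), Et2O, 0 °C → rt; inverse quench into cold 1 M HCl
Reagents that add atoms: methyllithium, [Li]C
Why: Addition of methyllithium to the lithium carboxylate gives a stable geminal dialkoxide that releases the methyl ketone only on hydrolysis, and the C1' hydrogen, shielded by the neighbouring quaternary carbon, should not be removed.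

Step 8
Reactants: 15 (3S,5E)-3-[2,6-bis(benzyloxy)-4-(triisopropylsilyloxy)benzyl]-4,4-dimethylhept-5-en-2-one
Product: 16 (4S,5S,7E)-5-[2,6-bis(benzyloxy)-4-(triisopropylsilyloxy)benzyl]-4,6,6-trimethylnona-1,7-dien-4-ol
Conditions: allylMgBr, Et2O–THF, −78 °C
Reagents that add atoms: allylmagnesium bromide, C=CC[Mg]Br
Why: Felkin–Anh-controlled 1,2-addition to the α-branched methyl ketone, in which the quaternary C6' substituent lies anti to the incoming allyl group and the nucleophile passes the C1' hydrogen, should set C2' as (S), that is hydroxyl trans to the arylmethyl group once the allyl carbon has become C3' of the ring (adding the ring carbon to a resident methyl group avoids the opposite epimer that methyl addition to the cyclic ketone would give).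

Step 9
Reactants: 16 (4S,5S,7E)-5-[2,6-bis(benzyloxy)-4-(triisopropylsilyloxy)benzyl]-4,6,6-trimethylnona-1,7-dien-4-ol
Product: 18 (1S,2S)-2-[2,6-bis(benzyloxy)-4-(triisopropylsilyloxy)benzyl]-1,3,3-trimethylcyclohexan-1-ol, via cyclohexenol 17 (not isolated)
Conditions: second-generation Grubbs catalyst RuCl2(=CHPh)(H2IMes)(PCy3) (5 mol%), ClCH2CH2Cl, 60 °C; then H2 (5 bar), 70 °C
Reagents that add atoms: none
Why: Ring-closing metathesis forms the C4'–C5' bond of the six-membered ring with loss of propene, and the ruthenium hydride generated from the same complex under hydrogen saturates the ring alkene (tandem metathesis–hydrogenation) without hydrogenolysis of benzyl ethers or change at either stereocentre.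

Step 10
Reactants: 18 (1S,2S)-2-[2,6-bis(benzyloxy)-4-(triisopropylsilyloxy)benzyl]-1,3,3-trimethylcyclohexan-1-ol
Product: 19 {[(1S,2S)-2-[2,6-bis(benzyloxy)-4-(triisopropylsilyloxy)benzyl]-1,3,3-trimethylcyclohexyl]oxy}triethylsilane
Conditions: Et3SiOTf, 2,6-lutidine, CH2Cl2, −20 → 0 °C
Reagents that add atoms: triethylsilyl trifluoromethanesulfonate, CC[Si](CC)(CC)OS(=O)(=O)C(F)(F)F
Why: Silyl ether formation with the silyl triflate and a non-nucleophilic base is the standard way to silylate a hindered tertiary alcohol.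

Step 11
Reactants: 19 {[(1S,2S)-2-[2,6-bis(benzyloxy)-4-(triisopropylsilyloxy)benzyl]-1,3,3-trimethylcyclohexyl]oxy}triethylsilane
Product: 20 3,5-bis(benzyloxy)-4-{[(1S,2S)-2,6,6-trimethyl-2-(triethylsilyloxy)cyclohexyl]methyl}phenol
Conditions: Bu4NF (1.0 equiv), THF, −40 → −10 °C; aq. NH4Cl
Reagents that add atoms: none
Why: Fluoride-mediated desilylation should take only the aryl silyl ether, since phenoxide is the far better leaving group and the tertiary triethylsilyl ether is sterically shielded.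

Step 12
Reactants: 20 3,5-bis(benzyloxy)-4-{[(1S,2S)-2,6,6-trimethyl-2-(triethylsilyloxy)cyclohexyl]methyl}phenol
Product: 21 2-bromo-3,5-bis(benzyloxy)-4-{[(1S,2S)-2,6,6-trimethyl-2-(triethylsilyloxy)cyclohexyl]methyl}phenol
Conditions: NBS (1.0 equiv), CH2Cl2, −78 → −30 °C
Reagents that add atoms: N-bromosuccinimide, O=C1CCC(=O)N1Br
Why: Electrophilic aromatic bromination ortho to the free phenol, where the para position is blocked by the side chain and the two ortho positions are equivalent, so one equivalent should give a single monobromide.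

Step 13
Reactants: 21 2-bromo-3,5-bis(benzyloxy)-4-{[(1S,2S)-2,6,6-trimethyl-2-(triethylsilyloxy)cyclohexyl]methyl}phenol
Product: 24 3,5-bis(benzyloxy)-2-(trimethylsilyl)-4-{[(1S,2S)-2,6,6-trimethyl-2-(triethylsilyloxy)cyclohexyl]methyl}phenyl trifluoromethanesulfonate, via aryl trimethylsilyl ether 22 (not isolated), via lithium silylphenoxide 23 (not isolated)
Conditions: (Me3Si)2NH, THF, 65 °C, then evaporation; n-BuLi, THF, −78 → −20 °C; Tf2O, −78 → 0 °C
Reagents that add atoms: hexamethyldisilazane, C[Si](C)(C)N[Si](C)(C)C; trifluoromethanesulfonic anhydride, O=S(=O)(OS(=O)(=O)C(F)(F)F)C(F)(F)F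
Why: O-silylation, bromine–lithium exchange and 1,3 oxygen-to-carbon silyl migration (retro-Brook rearrangement) place the trimethylsilyl group between the phenoxide and a benzyloxy group, and triflation of the phenoxide completes the 2-silylaryl triflate.

Step 14
Reactants: 25 3,4-bis(benzyloxy)benzaldehyde
Product: 26 1,2-bis(benzyloxy)-4-(2,2-dibromovinyl)benzene
Conditions: CBr4, PPh3, CH2Cl2, 0 °C
Reagents that add atoms: carbon tetrabromide, BrC(Br)(Br)Br
Why: Corey–Fuchs dibromo-olefination, a Wittig-type reaction of the dibromomethylene ylide with the aldehyde.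

Step 15
Reactants: 26 1,2-bis(benzyloxy)-4-(2,2-dibromovinyl)benzene
Product: 28 3-[3,4-bis(benzyloxy)phenyl]propiolic acid, via lithium acetylide 27 (not isolated)
Conditions: n-BuLi (2.2 equiv), THF, −78 → 0 °C; CO2, −78 °C; aq. HCl
Reagents that add atoms: carbon dioxide, O=C=O
Why: Bromine–lithium exchange and Fritsch–Buttenberg–Wiechell rearrangement (second stage of the Corey–Fuchs sequence) give the lithium acetylide, which is carboxylated by carbon dioxide.

Step 16
Reactants: 24 3,5-bis(benzyloxy)-2-(trimethylsilyl)-4-{[(1S,2S)-2,6,6-trimethyl-2-(triethylsilyloxy)cyclohexyl]methyl}phenyl trifluoromethanesulfonate; 28 3-[3,4-bis(benzyloxy)phenyl]propiolic acid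
Product: 30 3-[3,4-bis(benzyloxy)phenyl]-1-[2,4-bis(benzyloxy)-6-hydroxy-3-{[(1S,2S)-2,6,6-trimethyl-2-(triethylsilyloxy)cyclohexyl]methyl}phenyl]prop-2-yn-1-one, via aryne 29 (not isolated)
Conditions: CsF (4 equiv), 28 (1.5 equiv), THF, 100 °C, sealed tube
Reagents that add atoms: none
Why: Fluoride removes the trimethylsilyl group with loss of triflate to give aryne 29 (C4a≡C8a); the carboxylate of 28 bonds through oxygen to C8a, and the carbanion thus placed on C4a adds to the neighbouring acyloxy carbonyl, so that the transient four-membered adduct collapses to a C8a phenoxide carrying the ynone carbonyl on C4a. This is the known σ-insertion of arynes into the C–O bond of carboxylic acids, which gives ortho-hydroxyaryl ketones and, with arylpropiolic acids, leads on to flavones. No ring is closed and no stereocentre is formed, and the side-chain centres are remote from the reacting atoms. The regioselectivity needed is secured by the C5 benzyloxy group next to the aryne, which by induction and aryne distortion directs the nucleophile to the distal carbon C8a and stabilises the anion on C4a, and since the phenol from which 24 is made is symmetric the side chain necessarily ends up at C6. Acyl transfer has to outrun protonation of the aryl anion, which an aprotic medium without acetonitrile, a sparingly soluble fluoride source and heat should favour, and the shielded tertiary silyl ether and the benzyl ethers are expected to tolerate CsF. Any ynone that already cyclises in this flask is carried to the same flavone in step 17.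

Step 17
Reactants: 30 3-[3,4-bis(benzyloxy)phenyl]-1-[2,4-bis(benzyloxy)-6-hydroxy-3-{[(1S,2S)-2,6,6-trimethyl-2-(triethylsilyloxy)cyclohexyl]methyl}phenyl]prop-2-yn-1-one
Product: 32 5,7-bis(benzyloxy)-2-[3,4-bis(benzyloxy)phenyl]-6-{[(1S,2S)-2,6,6-trimethyl-2-(triethylsilyloxy)cyclohexyl]methyl}-4H-chromen-4-one, via aminoenone 31 (not isolated)
Conditions: Et2NH (3 equiv), EtOH–THF, 50 °C
Reagents that add atoms: none
Why: Conjugate addition of the secondary amine to the ynone gives a β-aminoenone in which the C8a phenol attacks C2 by 6-endo addition–elimination (oxa-Michael), closing ring C and excluding the 5-exo path to an aurone.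

Step 18
Reactants: 32 5,7-bis(benzyloxy)-2-[3,4-bis(benzyloxy)phenyl]-6-{[(1S,2S)-2,6,6-trimethyl-2-(triethylsilyloxy)cyclohexyl]methyl}-4H-chromen-4-one
Product: 34 2-(3,4-dihydroxyphenyl)-5,7-dihydroxy-6-{[(1S,2S)-2-hydroxy-2,6,6-trimethylcyclohexyl]methyl}-4H-chromen-4-one, via triethylsilyl ether 33 (not isolated)
Conditions: H2 (1 atm), Pd/C, THF–MeOH, rt; then 1 M HCl (aq), rt
Reagents that add atoms: none
Why: Hydrogenolysis over palladium cleaves the four benzyl ethers and dilute acid then hydrolyses the tertiary silyl ether, conditions under which the flavone C2=C3 bond, the tertiary alcohol and both stereocentres should stay intact.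

Compound list
1 | 2,4,6-trihydroxybenzaldehyde | O=Cc1c(O)cc(O)cc1O | starting material
2 | 2,6-dihydroxy-4-(triisopropylsilyloxy)benzaldehyde | O=Cc1c(O)cc(O[Si](C(C)C)(C(C)C)C(C)C)cc1O | intermediate
3 | 2,6-bis(benzyloxy)-4-(triisopropylsilyloxy)benzaldehyde | O=Cc1c(OCc2ccccc2)cc(O[Si](C(C)C)(C(C)C)C(C)C)cc1OCc1ccccc1 | intermediate
4 | Meldrum's acid (2,2-dimethyl-1,3-dioxane-4,6-dione) | CC1(C)OC(=O)CC(=O)O1 | starting material
5 | 5-[2,6-bis(benzyloxy)-4-(triisopropylsilyloxy)benzylidene]-2,2-dimethyl-1,3-dioxane-4,6-dione | CC1(C)OC(=O)C(=Cc2c(OCc3ccccc3)cc(O[Si](C(C)C)(C(C)C)C(C)C)cc2OCc2ccccc2)C(=O)O1 | intermediate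
6 | 5-[2,6-bis(benzyloxy)-4-(triisopropylsilyloxy)benzyl]-2,2-dimethyl-1,3-dioxane-4,6-dione | CC1(C)OC(=O)C(Cc2c(OCc3ccccc3)cc(O[Si](C(C)C)(C(C)C)C(C)C)cc2OCc2ccccc2)C(=O)O1 | intermediate
7 | 2-[2,6-bis(benzyloxy)-4-(triisopropylsilyloxy)benzyl]malonic acid | OC(=O)C(Cc1c(OCc2ccccc2)cc(O[Si](C(C)C)(C(C)C)C(C)C)cc1OCc1ccccc1)C(=O)O | intermediate
8 | 3-[2,6-bis(benzyloxy)-4-(triisopropylsilyloxy)phenyl]propanoic acid | OC(=O)CCc1c(OCc2ccccc2)cc(O[Si](C(C)C)(C(C)C)C(C)C)cc1OCc1ccccc1 | intermediate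
9 | mesityl oxide (4-methylpent-3-en-2-one) | CC(=O)C=C(C)C | starting material
10 | (R)-4-methylpent-3-en-2-ol | C[C@@H](O)C=C(C)C | intermediate
11 | (2R)-4-methylpent-3-en-2-yl 3-[2,6-bis(benzyloxy)-4-(triisopropylsilyloxy)phenyl]propanoate | C[C@@H](OC(=O)CCc1c(OCc2ccccc2)cc(O[Si](C(C)C)(C(C)C)C(C)C)cc1OCc1ccccc1)C=C(C)C | intermediate
12 | (E)-1-{[(2R)-4-methylpent-3-en-2-yl]oxy}-1-(trimethylsilyloxy)-3-[2,6-bis(benzyloxy)-4-(triisopropylsilyloxy)phenyl]prop-1-ene (arylmethyl group cis to the allylic oxygen) | C[C@@H](O/C(O[Si](C)(C)C)=C\Cc1c(OCc2ccccc2)cc(O[Si](C(C)C)(C(C)C)C(C)C)cc1OCc1ccccc1)C=C(C)C | intermediate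
13 | trimethylsilyl (2S,4E)-2-[2,6-bis(benzyloxy)-4-(triisopropylsilyloxy)benzyl]-3,3-dimethylhex-4-enoate | C[Si](C)(C)OC(=O)[C@@H](Cc1c(OCc2ccccc2)cc(O[Si](C(C)C)(C(C)C)C(C)C)cc1OCc1ccccc1)C(C)(C)/C=C/C | intermediate
14 | (2S,4E)-2-[2,6-bis(benzyloxy)-4-(triisopropylsilyloxy)benzyl]-3,3-dimethylhex-4-enoic acid | OC(=O)[C@@H](Cc1c(OCc2ccccc2)cc(O[Si](C(C)C)(C(C)C)C(C)C)cc1OCc1ccccc1)C(C)(C)/C=C/C | intermediate
15 | (3S,5E)-3-[2,6-bis(benzyloxy)-4-(triisopropylsilyloxy)benzyl]-4,4-dimethylhept-5-en-2-one | CC(=O)[C@@H](Cc1c(OCc2ccccc2)cc(O[Si](C(C)C)(C(C)C)C(C)C)cc1OCc1ccccc1)C(C)(C)/C=C/C | intermediate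
16 | (4S,5S,7E)-5-[2,6-bis(benzyloxy)-4-(triisopropylsilyloxy)benzyl]-4,6,6-trimethylnona-1,7-dien-4-ol | C=CC[C@](C)(O)[C@@H](Cc1c(OCc2ccccc2)cc(O[Si](C(C)C)(C(C)C)C(C)C)cc1OCc1ccccc1)C(C)(C)/C=C/C | intermediate
17 | (1S,6S)-6-[2,6-bis(benzyloxy)-4-(triisopropylsilyloxy)benzyl]-1,5,5-trimethylcyclohex-3-en-1-ol | CC1(C)C=CC[C@](C)(O)[C@H]1Cc1c(OCc2ccccc2)cc(O[Si](C(C)C)(C(C)C)C(C)C)cc1OCc1ccccc1 | intermediate
18 | (1S,2S)-2-[2,6-bis(benzyloxy)-4-(triisopropylsilyloxy)benzyl]-1,3,3-trimethylcyclohexan-1-ol | CC1(C)CCC[C@](C)(O)[C@H]1Cc1c(OCc2ccccc2)cc(O[Si](C(C)C)(C(C)C)C(C)C)cc1OCc1ccccc1 | intermediate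
19 | {[(1S,2S)-2-[2,6-bis(benzyloxy)-4-(triisopropylsilyloxy)benzyl]-1,3,3-trimethylcyclohexyl]oxy}triethylsilane | CC1(C)CCC[C@](C)(O[Si](CC)(CC)CC)[C@H]1Cc1c(OCc2ccccc2)cc(O[Si](C(C)C)(C(C)C)C(C)C)cc1OCc1ccccc1 | intermediate
20 | 3,5-bis(benzyloxy)-4-{[(1S,2S)-2,6,6-trimethyl-2-(triethylsilyloxy)cyclohexyl]methyl}phenol | CC1(C)CCC[C@](C)(O[Si](CC)(CC)CC)[C@H]1Cc1c(OCc2ccccc2)cc(O)cc1OCc1ccccc1 | intermediate
21 | 2-bromo-3,5-bis(benzyloxy)-4-{[(1S,2S)-2,6,6-trimethyl-2-(triethylsilyloxy)cyclohexyl]methyl}phenol | CC1(C)CCC[C@](C)(O[Si](CC)(CC)CC)[C@H]1Cc1c(OCc2ccccc2)cc(O)c(Br)c1OCc1ccccc1 | intermediate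
22 | [2-bromo-3,5-bis(benzyloxy)-4-{[(1S,2S)-2,6,6-trimethyl-2-(triethylsilyloxy)cyclohexyl]methyl}phenoxy]trimethylsilane | CC1(C)CCC[C@](C)(O[Si](CC)(CC)CC)[C@H]1Cc1c(OCc2ccccc2)cc(O[Si](C)(C)C)c(Br)c1OCc1ccccc1 | intermediate
23 | lithium 3,5-bis(benzyloxy)-2-(trimethylsilyl)-4-{[(1S,2S)-2,6,6-trimethyl-2-(triethylsilyloxy)cyclohexyl]methyl}phenoxide | CC1(C)CCC[C@](C)(O[Si](CC)(CC)CC)[C@H]1Cc1c(OCc2ccccc2)cc(O[Li])c([Si](C)(C)C)c1OCc1ccccc1 | intermediate
24 | 3,5-bis(benzyloxy)-2-(trimethylsilyl)-4-{[(1S,2S)-2,6,6-trimethyl-2-(triethylsilyloxy)cyclohexyl]methyl}phenyl trifluoromethanesulfonate | CC1(C)CCC[C@](C)(O[Si](CC)(CC)CC)[C@H]1Cc1c(OCc2ccccc2)cc(OS(=O)(=O)C(F)(F)F)c([Si](C)(C)C)c1OCc1ccccc1 | intermediate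
25 | 3,4-bis(benzyloxy)benzaldehyde | O=Cc1ccc(OCc2ccccc2)c(OCc2ccccc2)c1 | starting material
26 | 1,2-bis(benzyloxy)-4-(2,2-dibromovinyl)benzene | BrC(Br)=Cc1ccc(OCc2ccccc2)c(OCc2ccccc2)c1 | intermediate
27 | lithium [3,4-bis(benzyloxy)phenyl]acetylide | [Li]C#Cc1ccc(OCc2ccccc2)c(OCc2ccccc2)c1 | intermediate
28 | 3-[3,4-bis(benzyloxy)phenyl]propiolic acid | OC(=O)C#Cc1ccc(OCc2ccccc2)c(OCc2ccccc2)c1 | intermediate
29 | 3,5-bis(benzyloxy)-4-{[(1S,2S)-2,6,6-trimethyl-2-(triethylsilyloxy)cyclohexyl]methyl}-1,2-didehydrobenzene (aryne across C4a–C8a) | CC1(C)CCC[C@](C)(O[Si](CC)(CC)CC)[C@H]1CC1=C(OCc2ccccc2)C#CC=C1OCc1ccccc1 | intermediate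
30 | 3-[3,4-bis(benzyloxy)phenyl]-1-[2,4-bis(benzyloxy)-6-hydroxy-3-{[(1S,2S)-2,6,6-trimethyl-2-(triethylsilyloxy)cyclohexyl]methyl}phenyl]prop-2-yn-1-one | CC1(C)CCC[C@](C)(O[Si](CC)(CC)CC)[C@H]1Cc1c(OCc2ccccc2)cc(O)c(C(=O)C#Cc2ccc(OCc3ccccc3)c(OCc3ccccc3)c2)c1OCc1ccccc1 | intermediate
31 | 3-(diethylamino)-3-[3,4-bis(benzyloxy)phenyl]-1-[2,4-bis(benzyloxy)-6-hydroxy-3-{[(1S,2S)-2,6,6-trimethyl-2-(triethylsilyloxy)cyclohexyl]methyl}phenyl]prop-2-en-1-one (alkene geometry not defined) | CC1(C)CCC[C@](C)(O[Si](CC)(CC)CC)[C@H]1Cc1c(OCc2ccccc2)cc(O)c(C(=O)C=C(N(CC)CC)c2ccc(OCc3ccccc3)c(OCc3ccccc3)c2)c1OCc1ccccc1 | intermediate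
32 | 5,7-bis(benzyloxy)-2-[3,4-bis(benzyloxy)phenyl]-6-{[(1S,2S)-2,6,6-trimethyl-2-(triethylsilyloxy)cyclohexyl]methyl}-4H-chromen-4-one | CC1(C)CCC[C@](C)(O[Si](CC)(CC)CC)[C@H]1Cc1c(OCc2ccccc2)cc2oc(-c3ccc(OCc4ccccc4)c(OCc4ccccc4)c3)cc(=O)c2c1OCc1ccccc1 | intermediate
33 | 2-(3,4-dihydroxyphenyl)-5,7-dihydroxy-6-{[(1S,2S)-2,6,6-trimethyl-2-(triethylsilyloxy)cyclohexyl]methyl}-4H-chromen-4-one | CC1(C)CCC[C@](C)(O[Si](CC)(CC)CC)[C@H]1Cc1c(O)cc2oc(-c3ccc(O)c(O)c3)cc(=O)c2c1O | intermediate
34 | 2-(3,4-dihydroxyphenyl)-5,7-dihydroxy-6-{[(1S,2S)-2-hydroxy-2,6,6-trimethylcyclohexyl]methyl}-4H-chromen-4-one | CC1(C)CCC[C@](C)(O)[C@H]1Cc1c(O)cc2oc(-c3ccc(O)c(O)c3)cc(=O)c2c1O | target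

Total step count: 18. Longest linear sequence: 15 steps (steps 1–3, 5–13 and 16–18).

Steps most likely to fail

Step 16. The aryl anion formed after carboxylate addition may be protonated before the acyl group migrates, which would stop at O-arylation; the propiolate may also lose carbon dioxide on heating, or fluoride may begin to cleave the tertiary silyl ether. The fallback sets out from bromophenol 21 and acid 28 and comes back at ynone 30. Acid 28 would be coupled with N,O-dimethylhydroxylamine (EDC, CH2Cl2) to give N-methoxy-N-methyl-3-[3,4-bis(benzyloxy)phenyl]propiolamide F1. Bromophenol 21 would be treated with n-BuLi (2.2 equiv, THF, −78 °C) to give lithium 3,5-bis(benzyloxy)-2-lithio-4-{[(1S,2S)-2,6,6-trimethyl-2-(triethylsilyloxy)cyclohexyl]methyl}phenoxide F2. Acylation of F2 by F1, followed by acidic work-up of the stable tetrahedral adduct, should release 30 with the same regiochemistry, fixed here by the position of the bromine.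

Step 8. Facial selectivity in the addition to the α-branched ketone may be poor because of the early transition state of the allyl Grignard reagent, and enolisation may compete with addition. The fallback sets out from ketone 15 and comes back at dienol 16. Dimethylsulfonium methylide (Me3SI, n-BuLi, THF, −10 °C) would add irreversibly as a bulkier one-carbon nucleophile along the same Felkin–Anh trajectory and close to (2R)-2-{(2S,4E)-1-[2,6-bis(benzyloxy)-4-(triisopropylsilyloxy)phenyl]-3,3-dimethylhex-4-en-2-yl}-2-methyloxirane F3. Its methylene terminus would then be opened by vinylmagnesium bromide with catalytic copper iodide (CuI), which gives 16 with the C2'–C3' bond made in the first stage and the allyl unit completed in the second.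

Step 6. Enantiomeric purity may be eroded, because any ester enolised to the other ketene acetal geometry rearranges to the mirror-image acid, and incomplete enantiopurity of 10 adds to this. The fallback sets out from acid 14 as obtained and comes back to 14. Classical resolution would take over as the source of enantiopurity: the acid would be crystallised as 1-phenylethylammonium (2S,4E)-2-[2,6-bis(benzyloxy)-4-(triisopropylsilyloxy)benzyl]-3,3-dimethylhex-4-enoate F4, with the enantiomer of the amine chosen to make this the less soluble salt. Acidification of the recrystallised salt should return 14 free of its enantiomer before the ketone is made.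

Further compounds
F1 | step 16 | N-methoxy-N-methyl-3-[3,4-bis(benzyloxy)phenyl]propiolamide | CON(C)C(=O)C#Cc1ccc(OCc2ccccc2)c(OCc2ccccc2)c1
F2 | step 16 | lithium 3,5-bis(benzyloxy)-2-lithio-4-{[(1S,2S)-2,6,6-trimethyl-2-(triethylsilyloxy)cyclohexyl]methyl}phenoxide | CC1(C)CCC[C@](C)(O[Si](CC)(CC)CC)[C@H]1Cc1c(OCc2ccccc2)cc(O[Li])c([Li])c1OCc1ccccc1
F3 | step 8 | (2R)-2-{(2S,4E)-1-[2,6-bis(benzyloxy)-4-(triisopropylsilyloxy)phenyl]-3,3-dimethylhex-4-en-2-yl}-2-methyloxirane | O1C[C@@]1(C)[C@@H](Cc1c(OCc2ccccc2)cc(O[Si](C(C)C)(C(C)C)C(C)C)cc1OCc1ccccc1)C(C)(C)/C=C/C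
F4 | step 6 | 1-phenylethylammonium (2S,4E)-2-[2,6-bis(benzyloxy)-4-(triisopropylsilyloxy)benzyl]-3,3-dimethylhex-4-enoate (hand of the amine not drawn) | [O-]C(=O)[C@@H](Cc1c(OCc2ccccc2)cc(O[Si](C(C)C)(C(C)C)C(C)C)cc1OCc1ccccc1)C(C)(C)/C=C/C.CC([NH3+])c1ccccc1
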